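1. The delta run was charged with 0.070 M of starting material. The epsilon run, which is the flask asked about followed so far, was charged with 0.14 M.

in all of them: gas 40 mM (held)
- epsilon: starting material 0.14 M (fed, over 2.5 min); the very flask that is asked about, followed so far; the fed solution adds 0.10 times the starting volume
- delta: starting material 0.070 M (fed, over 2.5 min); run made earlier; the fed solution adds 0.10 times the starting volume
- flask: starting material 0.14 M (fed, over 2.5 min); the fed solution adds 0.10 times the starting volume; time 1.5 h

- epsilon (time / min: target / %): 0.833: 8; 3.00: 24; 12.0: 1; 50.0: 4
- delta (time / min: target / %): 0.833: 10; 4.00: 18; 15.0: 0; 60.0: 0

(readings scatter by 1.5 percentage points)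

- every charge counts on the volume at the start, and the solution that is fed holds the whole dose
- at the start none of the gas is in solution
- a reading or a percentage of target counts all its forms, free or not
- percentages count the whole charge, also what has not yet gone in

* time, not beyond 1.5 h, at which the flask holds most target
* the amount of target, in percent of the starting material charged, at that time
* earliest time at which at least nineteen twentieths of that best amount are there, in min
* latest time at which they still are

2. I wrote the balance of the gas, assuming that one gas goes into each target. A saturated solution holds 40 mM, which is less than the charge, so with a single filling of dissolved gas, gas would be the limiting reagent. I therefore defined the filling number N, the charge over the saturation concentration, which for this flask is 3.50.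

3. I then took two ways to the gas crossed by 0.833 min, when both runs had received the same fraction of their feed. On that assumption, target read in concentration is a floor for that gas. Epsilon's reading gives 11.2 mM and delta's gives 7.00 mM. I expected a match, since the gas is held alike in both runs. The gap of 4.20 mM is about twice the 2.10 mM that one epsilon reading carries, so I kept the match as a rough one. The percentages cheat here: delta's reading of 10 % stands above epsilon's 8 %, yet its charge is smaller.

4. At 3.00 min, after the feed had ended, epsilon's target reading came to 0.840 fillings, fewer than N, so my own reckoning put the peak after the feed, near that reading of 24 %.

5. The forecast gave 0.048 h (range 0.04 h to 0.06 h), 25 % (22 % to 30 %), opening at 2.4 min and shutting at 0.057 h. Its ground was: “I therefore expect the maximum just after the feed ends”.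

6. The flask gave 22.7 % at 0.0576 h, with the window running from 2.68 min to 0.0700 h.

    starting material + coupling partner ⇌ target (K = 116 M⁻¹, k = 3.79 M⁻¹ s⁻¹)
    starting material + coupling partner → isomer of the product (k = 1.60 M⁻¹ s⁻¹)
    gas ⇌ coupling partner, rate k3*(csat - [coupling partner]) (kL = 0.0144 s⁻¹)
    crystals ⇌ target, rate k4*(cs4 - [target]) while solid is left; crystals form when [target] > cs4 (solubility = 35.0 mM, k = 0.988 s⁻¹)

At the best time this flask held 27.0 % starting material and 50.3 % isomer of the product. Counting target, isomer and free coupling partner, on the starting volume, 110 mM of gas had crossed, which is 2.75 of the 3.50 fillings, at an average pace of 31.9 mM min⁻¹.

For the neighbour flask charged with 0.56 M, N is 14.0, and at that pace I reckoned 17.6 min for that much gas to cross, inside 1.5 h. Computed, that neighbour peaks at 12.0 % and has 0 % starting material left and 100 % isomer of the product at 1.50 h.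

(The readings come from a simulation on assumed constants; noise was put on by code.)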